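## Retrosynthetic overview

1. Chlorovulone III ⇒ (MnO2 oxidation at C9, O-desilylation at C12) ⇒ a 5-alkylidenecyclopent-2-en-1-ol. The only ring (C8–C9–C10–C11–C12) is made in the key step; everything before it is acyclic.
2. Key disconnections C8–C9 (ring closure) and C6–C7: nickel-catalysed three-component coupling of an acyclic C7–C20 ynal (aldehyde C9, terminal alkyne C7≡C8) with the C1–C6 alkenylzirconium from methyl hex-5-ynoate.
3. Enabling feature: in the target the carbonyl carbon C9 and C6 are cis on the exocyclic C7=C8 bond of the five-membered ring (7Z), and C9 is tied to C8 by the cis C10=C11–C12 bridge. This is the imprint of a syn addition of C9 and C6 across a terminal C7≡C8 alkyne.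
4. Ynal ⇒ C9 by retentive formylation of an α-chlorovinyllithium; C10 (with Cl) by Takai olefination of a C11 aldehyde.
5. C12 (the only stereocentre) ⇒ Sharpless epoxidation of a 2-alkynylallyl alcohol (2-bromoallyl alcohol + trimethylsilylacetylene); C13–C20 ⇒ epoxide opening by heptynyllithium, then Lindlar reduction.

Key step: step 11

Remark: atoms are numbered as in the prostanoid skeleton of the target (C1 ester carbon, C9 ketone carbon, C12 carbinol carbon, C20 terminal methyl). The two C9 epimers formed in step 11 are carried as a mixture because step 13 removes that centre.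

## Route

Step 1
Reactants: 1 2-bromoprop-2-en-1-ol; 2 ethynyltrimethylsilane
Product: 3 2-methylidene-4-(trimethylsilyl)but-3-yn-1-ol
Conditions: PdCl2(PPh3)2 (2 mol %), CuI (4 mol %), Et3N, THF, rt
Reagents that add atoms: none
Why: Sonogashira coupling of a 2-bromoalkene with a terminal alkyne tolerates the free allylic alcohol and creates no stereocentre.

Step 2
Reactants: 3 2-methylidene-4-(trimethylsilyl)but-3-yn-1-ol
Product: 4 [(2S)-2-[(trimethylsilyl)ethynyl]oxiran-2-yl]methanol
Conditions: Ti(OiPr)4 (0.2 equiv), L-(+)-diethyl tartrate (0.24 equiv), t-BuOOH (2 equiv, decane), 4 Å molecular sieves, CH2Cl2, −20 °C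
Reagents that add atoms: tert-butyl hydroperoxide, CC(C)(C)OO
Why: Sharpless asymmetric epoxidation of a 2-substituted allylic alcohol, in which the L-(+)-tartrate complex delivers oxygen to the face that gives the (S)-epoxy alcohol (the same face as in (S)-glycidol formation), so that the epoxide oxygen becomes the C12 oxygen of the target with the required configuration.

Step 3
Reactants: 4 [(2S)-2-[(trimethylsilyl)ethynyl]oxiran-2-yl]methanol
Product: 5 triethyl{[(2R)-2-[(trimethylsilyl)ethynyl]oxiran-2-yl]methoxy}silane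
Conditions: Et3SiCl, imidazole, CH2Cl2, 0 °C
Reagents that add atoms: chlorotriethylsilane, CC[Si](CC)(CC)Cl
Why: Routine silylation of a primary alcohol; the TES ether is chosen because step 7 oxidises it directly, and the descriptor changes to R only through the CIP priorities.

Step 4
Reactants: 5 triethyl{[(2R)-2-[(trimethylsilyl)ethynyl]oxiran-2-yl]methoxy}silane; 6 hept-1-yne
Product: 8 (2S)-1-[(triethylsilyl)oxy]-2-[(trimethylsilyl)ethynyl]dec-4-yn-2-ol, via lithium hept-1-yn-1-ide 7 (not isolated)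
Conditions: 6, n-BuLi, THF, −78 °C; BF3·OEt2; then 5, −78 °C; H2O
Reagents that add atoms: none
Why: BF3-promoted opening of an epoxide by an alkynyllithium (Yamaguchi alkynylation) proceeds by SN2 attack at the unsubstituted CH2 (C13), so no bond to C12 is broken and its configuration is retained.

Step 5
Reactants: 8 (2S)-1-[(triethylsilyl)oxy]-2-[(trimethylsilyl)ethynyl]dec-4-yn-2-ol
Product: 9 (2S)-2-[(tert-butyldimethylsilyl)oxy]-1-[(triethylsilyl)oxy]-2-[(trimethylsilyl)ethynyl]dec-4-yne
Conditions: t-BuMe2SiOTf, 2,6-lutidine, CH2Cl2, −78 to 0 °C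
Reagents that add atoms: tert-butyldimethylsilyl trifluoromethanesulfonate, CC(C)(C)[Si](C)(C)OS(=O)(=O)C(F)(F)F
Why: Silyl triflate with 2,6-lutidine silylates hindered tertiary alcohols, and the bulkier TBS group is placed on the C12 oxygen because it must survive the Swern conditions of step 7 and resist 1,4 O-to-C silyl migration in the cis-lithioalkene of step 9.

Step 6
Reactants: 9 (2S)-2-[(tert-butyldimethylsilyl)oxy]-1-[(triethylsilyl)oxy]-2-[(trimethylsilyl)ethynyl]dec-4-yne
Product: 10 (2S,4Z)-2-[(tert-butyldimethylsilyl)oxy]-1-[(triethylsilyl)oxy]-2-[(trimethylsilyl)ethynyl]dec-4-ene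
Conditions: H2 (1 atm), Pd/CaCO3 poisoned with Pb(OAc)2 (Lindlar catalyst), quinoline, EtOAc, rt
Reagents that add atoms: none
Why: Lindlar semihydrogenation adds H2 syn to the unhindered dialkyl alkyne and sets the 14Z bond, while the silyl-capped alkyne on the fully substituted C12 is much more hindered and should survive.

Step 7
Reactants: 10 (2S,4Z)-2-[(tert-butyldimethylsilyl)oxy]-1-[(triethylsilyl)oxy]-2-[(trimethylsilyl)ethynyl]dec-4-ene
Product: 11 (2S,4Z)-2-[(tert-butyldimethylsilyl)oxy]-2-[(trimethylsilyl)ethynyl]dec-4-enal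
Conditions: (COCl)2, DMSO, CH2Cl2, −78 °C; Et3N, −78 to −20 °C
Reagents that add atoms: none
Why: Swern conditions convert primary TES ethers directly into aldehydes (oxidative desilylation) while tertiary TBS ethers stay intact, and the α-quaternary aldehyde cannot epimerise.

Step 8
Reactants: 11 (2S,4Z)-2-[(tert-butyldimethylsilyl)oxy]-2-[(trimethylsilyl)ethynyl]dec-4-enal
Product: 12 (1E,3R,5Z)-3-[(tert-butyldimethylsilyl)oxy]-1-chloro-3-[(trimethylsilyl)ethynyl]undeca-1,5-diene
Conditions: CrCl2 (6 equiv), CHCl3 (2 equiv), THF, 65 °C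
Reagents that add atoms: chloroform, ClC(Cl)Cl
Why: Takai chloro-olefination adds C10 with its chlorine and should give mainly the (E)-1-chloroalkene, also from hindered aldehydes; the silyl ethers and both π systems are inert to CrCl2.

Step 9
Reactants: 12 (1E,3R,5Z)-3-[(tert-butyldimethylsilyl)oxy]-1-chloro-3-[(trimethylsilyl)ethynyl]undeca-1,5-diene
Product: 14 (2E,4R,6Z)-4-[(tert-butyldimethylsilyl)oxy]-2-chloro-4-[(trimethylsilyl)ethynyl]dodeca-2,6-dienal, via α-chlorovinyllithium 13 (not isolated)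
Conditions: s-BuLi (1.3 equiv), THF/Et2O/pentane, −105 °C; DMF, −105 to −78 °C; H2O
Reagents that add atoms: N,N-dimethylformamide, CN(C)C=O
Why: α-Deprotonation of an (E)-1-chloroalkene gives a configurationally stable α-chlorovinyllithium carbenoid at −105 °C (the group anti to chlorine is the poorly migrating tertiary C12, so Fritsch–Buttenberg–Wiechell rearrangement is slow), and formylation with DMF occurs with retention, which places the new C9 aldehyde cis to C12.

Step 10
Reactants: 14 (2E,4R,6Z)-4-[(tert-butyldimethylsilyl)oxy]-2-chloro-4-[(trimethylsilyl)ethynyl]dodeca-2,6-dienal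
Product: 15 (2E,4R,6Z)-4-[(tert-butyldimethylsilyl)oxy]-2-chloro-4-ethynyldodeca-2,6-dienal
Conditions: AgNO3 (20 mol %), acetone/H2O/CH2Cl2, rt
Reagents that add atoms: none
Why: Silver-catalysed protodesilylation cleaves only the alkynyl–SiMe3 bond under neutral conditions, sparing the O-silyl ether, the aldehyde and the base-sensitive cis-enal geometry.

Step 11
Reactants: 15 (2E,4R,6Z)-4-[(tert-butyldimethylsilyl)oxy]-2-chloro-4-ethynyldodeca-2,6-dienal; 16 methyl hex-5-ynoate
Product: 18 methyl (5E,7E)-7-[(2R)-2-[(tert-butyldimethylsilyl)oxy]-4-chloro-5-hydroxy-2-[(2Z)-oct-2-en-1-yl]cyclopent-3-en-1-ylidene]hept-5-enoate (both C9 epimers; C6 cis to C9), via alkenylzirconocene chloride 17 (not isolated)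
Conditions: 16 (1.6 equiv), Cp2Zr(H)Cl (1.5 equiv), THF, rt; then ZnCl2 (20 mol %), Ni(cod)2 (10 mol %), slow addition of 15, THF, 0 °C; aq. NH4Cl
Reagents that add atoms: none
Why: Zerovalent nickel binds the aldehyde C9=O and the terminal alkyne C7≡C8 of 15 and couples them by oxidative cyclization to an oxanickelacyclopentene (O–C9–C8=C7–Ni), which forms the C8–C9 bond; the alkenyl group of 17 is then passed (through zinc) to nickel, and C6–C7 reductive elimination releases the zirconium alkoxide of 18. The closest known reaction type is the nickel-catalysed alkylative (three-component) cyclization of ynals with organozinc or alkenylzirconium reagents. The carbocycle (C8, C9, C10, C11, C12) closes in the 5-exo-dig mode with C7 left outside the ring, and the short cis C10=C11–C12 tether allows no other union of aldehyde and alkyne. The only new stereocentre, the C9 carbinol, is not controlled and need not be, since step 13 turns it into the ketone; C12 is untouched, the C7=C8 geometry follows from the cis arrangement of C9 and nickel in the metallacycle and retention in the reductive elimination (C6 ends cis to C9, named 7E in the alcohol only because of CIP priorities), and the 5E bond comes unchanged from the syn hydrozirconation of 16. The step needs chemoselectivity for oxidative cyclization over insertion of nickel into the C10–Cl bond and over direct 1,2-addition of the alkenylmetal to the enal; the phosphine-free catalyst at 0 °C, the chelating ynal (aldehyde and alkyne held together by the cis C10=C11 bond built in step 9) and the low nucleophilicity of the alkenylzirconium, activated only by substoichiometric ZnCl2, are expected to secure this.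

Step 12
Reactants: 18 methyl (5E,7E)-7-[(2R)-2-[(tert-butyldimethylsilyl)oxy]-4-chloro-5-hydroxy-2-[(2Z)-oct-2-en-1-yl]cyclopent-3-en-1-ylidene]hept-5-enoate
Product: 19 methyl (5E,7E)-7-[(2R)-4-chloro-2,5-dihydroxy-2-[(2Z)-oct-2-en-1-yl]cyclopent-3-en-1-ylidene]hept-5-enoate (both C9 epimers)
Conditions: Bu4NF, THF, 0 °C to rt; H2O
Reagents that add atoms: none
Why: Fluoride cleavage of the tertiary TBS ether is done at the alcohol stage, where no base-sensitive cross-conjugated dienone is yet present, and the methyl ester and vinyl chloride are inert to Bu4NF at this temperature.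

Step 13
Reactants: 19 methyl (5E,7E)-7-[(2R)-4-chloro-2,5-dihydroxy-2-[(2Z)-oct-2-en-1-yl]cyclopent-3-en-1-ylidene]hept-5-enoate
Product: 20 chlorovulone III, methyl (5E,7Z)-7-[(2R)-4-chloro-2-hydroxy-2-[(2Z)-oct-2-en-1-yl]-5-oxocyclopent-3-en-1-ylidene]hept-5-enoate
Conditions: activated MnO2 (excess), CH2Cl2, rt
Reagents that add atoms: none
Why: MnO2 oxidises allylic secondary alcohols chemoselectively under neutral heterogeneous conditions (the C9 carbinol is allylic on both sides, the tertiary C12 alcohol cannot be oxidised), both C9 epimers converge on the ketone, and the C7=C8 geometry (C6 cis to C9, now named 7Z) is not touched.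

## Compound list

1 | 2-bromoprop-2-en-1-ol | OCC(Br)=C | starting material
2 | ethynyltrimethylsilane | C#C[Si](C)(C)C | starting material
3 | 2-methylidene-4-(trimethylsilyl)but-3-yn-1-ol | OCC(=C)C#C[Si](C)(C)C | intermediate
4 | [(2S)-2-[(trimethylsilyl)ethynyl]oxiran-2-yl]methanol | OC[C@@]1(C#C[Si](C)(C)C)CO1 | intermediate
5 | triethyl{[(2R)-2-[(trimethylsilyl)ethynyl]oxiran-2-yl]methoxy}silane | CC[Si](CC)(CC)OC[C@@]1(C#C[Si](C)(C)C)CO1 | intermediate
6 | hept-1-yne | C#CCCCCC | starting material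
7 | lithium hept-1-yn-1-ide | [Li]C#CCCCCC | intermediate
8 | (2S)-1-[(triethylsilyl)oxy]-2-[(trimethylsilyl)ethynyl]dec-4-yn-2-ol | CC[Si](CC)(CC)OC[C@@](O)(C#C[Si](C)(C)C)CC#CCCCCC | intermediate
9 | (2S)-2-[(tert-butyldimethylsilyl)oxy]-1-[(triethylsilyl)oxy]-2-[(trimethylsilyl)ethynyl]dec-4-yne | CC[Si](CC)(CC)OC[C@@](O[Si](C)(C)C(C)(C)C)(C#C[Si](C)(C)C)CC#CCCCCC | intermediate
10 | (2S,4Z)-2-[(tert-butyldimethylsilyl)oxy]-1-[(triethylsilyl)oxy]-2-[(trimethylsilyl)ethynyl]dec-4-ene | CC[Si](CC)(CC)OC[C@@](O[Si](C)(C)C(C)(C)C)(C#C[Si](C)(C)C)C/C=C\CCCCC | intermediate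
11 | (2S,4Z)-2-[(tert-butyldimethylsilyl)oxy]-2-[(trimethylsilyl)ethynyl]dec-4-enal | O=C[C@@](O[Si](C)(C)C(C)(C)C)(C#C[Si](C)(C)C)C/C=C\CCCCC | intermediate
12 | (1E,3R,5Z)-3-[(tert-butyldimethylsilyl)oxy]-1-chloro-3-[(trimethylsilyl)ethynyl]undeca-1,5-diene | Cl/C=C/[C@@](O[Si](C)(C)C(C)(C)C)(C#C[Si](C)(C)C)C/C=C\CCCCC | intermediate
13 | [(1E,3R,5Z)-3-[(tert-butyldimethylsilyl)oxy]-1-chloro-3-[(trimethylsilyl)ethynyl]undeca-1,5-dien-1-yl]lithium (lithium cis to C3) | Cl/C([Li])=C/[C@@](O[Si](C)(C)C(C)(C)C)(C#C[Si](C)(C)C)C/C=C\CCCCC | intermediate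
14 | (2E,4R,6Z)-4-[(tert-butyldimethylsilyl)oxy]-2-chloro-4-[(trimethylsilyl)ethynyl]dodeca-2,6-dienal | Cl/C(C=O)=C/[C@@](O[Si](C)(C)C(C)(C)C)(C#C[Si](C)(C)C)C/C=C\CCCCC | intermediate
15 | (2E,4R,6Z)-4-[(tert-butyldimethylsilyl)oxy]-2-chloro-4-ethynyldodeca-2,6-dienal | Cl/C(C=O)=C/[C@@](O[Si](C)(C)C(C)(C)C)(C#C)C/C=C\CCCCC | intermediate
16 | methyl hex-5-ynoate | C#CCCCC(=O)OC | starting material
17 | chlorobis(η5-cyclopentadienyl)[(1E)-6-methoxy-6-oxohex-1-en-1-yl]zirconium | COC(=O)CCC/C=C/[Zr](Cl)(C1C=CC=C1)C1C=CC=C1 | intermediate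
18 | methyl (5E,7E)-7-[(2R)-2-[(tert-butyldimethylsilyl)oxy]-4-chloro-5-hydroxy-2-[(2Z)-oct-2-en-1-yl]cyclopent-3-en-1-ylidene]hept-5-enoate (both C9 epimers; C6 cis to C9) | CCCCC/C=C\C[C@@]1(O[Si](C)(C)C(C)(C)C)C=C(Cl)C(O)/C1=C\C=C\CCCC(=O)OC | intermediate
19 | methyl (5E,7E)-7-[(2R)-4-chloro-2,5-dihydroxy-2-[(2Z)-oct-2-en-1-yl]cyclopent-3-en-1-ylidene]hept-5-enoate (both C9 epimers) | CCCCC/C=C\C[C@@]1(O)C=C(Cl)C(O)/C1=C\C=C\CCCC(=O)OC | intermediate
20 | chlorovulone III, methyl (5E,7Z)-7-[(2R)-4-chloro-2-hydroxy-2-[(2Z)-oct-2-en-1-yl]-5-oxocyclopent-3-en-1-ylidene]hept-5-enoate | CCCCC/C=C\C[C@@]1(O)C=C(Cl)C(=O)/C1=C\C=C\CCCC(=O)OC | target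

## Step count and risks

Total step count: 13. Longest linear sequence: 13 steps (from 1; fragment 16 enters in step 11 without separate steps).

Steps most likely to fail:

**Step 11.** Nickel may insert into the activated C10–Cl bond, the alkenylmetal may add directly (uncatalysed) to the enal carbonyl, or the terminal alkyne may be oligomerised by nickel before oxidative cyclization. The fallback keeps the C8–C9 closure and the syn-addition logic but separates the events; it sets out from 15 and comes back to the route at 18. Syn diboration of the terminal alkyne of 15 with bis(pinacolato)diboron under Pt(PPh3)4 catalysis (toluene, 80 °C) should give (2E,4R,6Z)-4-[(E)-1,2-bis(4,4,5,5-tetramethyl-1,3,2-dioxaborolan-2-yl)ethenyl]-4-[(tert-butyldimethylsilyl)oxy]-2-chlorododeca-2,6-dienal F1, with both boron atoms on the same side of C7=C8. A Suzuki–Miyaura coupling (PdCl2(dppf), K3PO4, THF/H2O, rt) with methyl (5E)-6-iodohex-5-enoate F2 (from 16 by hydrozirconation with Cp2Zr(H)Cl and iodinolysis with I2) should take place at the less hindered terminal C7–B bond and give methyl (5E,7E,9R,10E)-9-[(tert-butyldimethylsilyl)oxy]-11-chloro-9-[(2Z)-oct-2-en-1-yl]-12-oxo-8-(4,4,5,5-tetramethyl-1,3,2-dioxaborolan-2-yl)dodeca-5,7,10-trienoate F3, in which the remaining boryl group on C8 is cis to C6. Rhodium-catalysed intramolecular 1,2-addition of this alkenylboronate to the aldehyde ([Rh(cod)OH]2, dioxane/H2O, 50 °C) then forms the C8–C9 bond with retention at C8 and gives 18. No zerovalent nickel and no alkenylzinc species are present in this sequence.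

**Step 9.** The α-chlorovinyllithium may decompose (rearrangement to the alkyne or loss of LiCl), lose its configuration, or suffer 1,4 O-to-C silyl migration before it is formylated. The fallback builds the cis chloro-enal by syn hydrostannation of an ynal instead; it sets out from 11 and comes back at 14. Corey–Fuchs olefination of 11 (CBr4, PPh3, Et3N, CH2Cl2, 0 °C) gives (3R,5Z)-1,1-dibromo-3-[(tert-butyldimethylsilyl)oxy]-3-[(trimethylsilyl)ethynyl]undeca-1,5-diene F4. Treatment with n-BuLi (2.2 equiv, THF, −78 °C) and then DMF gives (4R,6Z)-4-[(tert-butyldimethylsilyl)oxy]-4-[(trimethylsilyl)ethynyl]dodec-6-en-2-ynal F5. Syn hydrostannation with Bu3SnH under Pd(PPh3)4 catalysis (THF, 0 °C), which places tin α to the carbonyl and hydrogen on C11, gives (2E,4R,6Z)-4-[(tert-butyldimethylsilyl)oxy]-2-(tributylstannyl)-4-[(trimethylsilyl)ethynyl]dodeca-2,6-dienal F6 with the aldehyde cis to C12. Chlorodestannylation with CuCl2 (THF, rt), with retention, gives 14.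

**Step 4.** The Lewis acid may ionise the tertiary propargylic C–O bond of the epoxide (rearrangement to an aldehyde or attack through the alkyne) instead of allowing clean SN2 opening; in addition, the later semihydrogenation (step 6) may over-reduce or touch the silylalkyne. The fallback uses a Lewis-acid-free opening and a Wittig reaction for the Z-alkene; it sets out from 5 and comes back at 10. 2-Lithio-1,3-dithiane (1,3-dithiane, n-BuLi, THF, −30 °C) opens 5 at C13 to give (2S)-1-(1,3-dithian-2-yl)-3-[(triethylsilyl)oxy]-2-[(trimethylsilyl)ethynyl]propan-2-ol F7. Silylation (t-BuMe2SiOTf, 2,6-lutidine, CH2Cl2) gives (2S)-2-[(tert-butyldimethylsilyl)oxy]-1-(1,3-dithian-2-yl)-3-[(triethylsilyl)oxy]-2-[(trimethylsilyl)ethynyl]propane F8. Dithiane removal (MeI, CaCO3, MeCN/H2O) gives (3S)-3-[(tert-butyldimethylsilyl)oxy]-3-{[(triethylsilyl)oxy]methyl}-5-(trimethylsilyl)pent-4-ynal F9. A Z-selective Wittig reaction with the ylide from hexyltriphenylphosphonium bromide and NaN(SiMe3)2 (THF, −78 °C) gives 10.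

## Further compounds

F1 | step 11 | (2E,4R,6Z)-4-[(E)-1,2-bis(4,4,5,5-tetramethyl-1,3,2-dioxaborolan-2-yl)ethenyl]-4-[(tert-butyldimethylsilyl)oxy]-2-chlorododeca-2,6-dienal | Cl/C(C=O)=C/[C@@](O[Si](C)(C)C(C)(C)C)(/C(B1OC(C)(C)C(C)(C)O1)=C/B1OC(C)(C)C(C)(C)O1)C/C=C\CCCCC
F2 | step 11 | methyl (5E)-6-iodohex-5-enoate | COC(=O)CCC/C=C/I
F3 | step 11 | methyl (5E,7E,9R,10E)-9-[(tert-butyldimethylsilyl)oxy]-11-chloro-9-[(2Z)-oct-2-en-1-yl]-12-oxo-8-(4,4,5,5-tetramethyl-1,3,2-dioxaborolan-2-yl)dodeca-5,7,10-trienoate | Cl/C(C=O)=C/[C@@](O[Si](C)(C)C(C)(C)C)(/C(B1OC(C)(C)C(C)(C)O1)=C/C=C/CCCC(=O)OC)C/C=C\CCCCC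
F4 | step 9 | (3R,5Z)-1,1-dibromo-3-[(tert-butyldimethylsilyl)oxy]-3-[(trimethylsilyl)ethynyl]undeca-1,5-diene | BrC(Br)=C[C@@](O[Si](C)(C)C(C)(C)C)(C#C[Si](C)(C)C)C/C=C\CCCCC
F5 | step 9 | (4R,6Z)-4-[(tert-butyldimethylsilyl)oxy]-4-[(trimethylsilyl)ethynyl]dodec-6-en-2-ynal | O=CC#C[C@@](O[Si](C)(C)C(C)(C)C)(C#C[Si](C)(C)C)C/C=C\CCCCC
F6 | step 9 | (2E,4R,6Z)-4-[(tert-butyldimethylsilyl)oxy]-2-(tributylstannyl)-4-[(trimethylsilyl)ethynyl]dodeca-2,6-dienal | CCCC[Sn](CCCC)(CCCC)/C(C=O)=C/[C@@](O[Si](C)(C)C(C)(C)C)(C#C[Si](C)(C)C)C/C=C\CCCCC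
F7 | step 4 | (2S)-1-(1,3-dithian-2-yl)-3-[(triethylsilyl)oxy]-2-[(trimethylsilyl)ethynyl]propan-2-ol | CC[Si](CC)(CC)OC[C@@](O)(C#C[Si](C)(C)C)CC1SCCCS1
F8 | step 4 | (2S)-2-[(tert-butyldimethylsilyl)oxy]-1-(1,3-dithian-2-yl)-3-[(triethylsilyl)oxy]-2-[(trimethylsilyl)ethynyl]propane | CC[Si](CC)(CC)OC[C@@](O[Si](C)(C)C(C)(C)C)(C#C[Si](C)(C)C)CC1SCCCS1
F9 | step 4 | (3S)-3-[(tert-butyldimethylsilyl)oxy]-3-{[(triethylsilyl)oxy]methyl}-5-(trimethylsilyl)pent-4-ynal | CC[Si](CC)(CC)OC[C@@](O[Si](C)(C)C(C)(C)C)(C#C[Si](C)(C)C)CC=O
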